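Of the target the violet run showed at 15.0 h, 37.5% was left at 120 h, and of what the teal run showed at 4.00 h, 50.5% was left at 20.0 h, and I began from these leftovers.

common to all: substrate 10 mM

| run | partner | temperature | remark | time |
|---|---|---|---|---|
| violet | 2.5 equiv | 1 °C | run made earlier |  |
| teal | 3.8 equiv | 26 °C | run made earlier |  |
| south-east | 5.00 equiv | 20 °C |  | 40 h |
| south | 5.00 equiv | −10 °C |  | 40 h |
| east | 5.00 equiv | 5 °C |  | 40 h |
| west | 5.00 equiv | 35 °C |  | 40 h |

| run | time / h | target / % |
|---|---|---|
| violet | 15.0 | 8.0 |
| violet | 40.0 | 6.5 |
| violet | 48.0 | 5.6 |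
| violet | 72.0 | 5.9 |
| violet | 96.0 | 4.6 |
| violet | 120 | 3.0 |
| teal | 4.00 | 10.7 |
| teal | 6.00 | 10.4 |
| teal | 8.00 | 9.1 |
| teal | 15.0 | 7.0 |
| teal | 20.0 | 5.4 |
| teal | 30.0 | 4.2 |
| teal | 50.0 | 3.4 |

(scatter of a reading: 0.5 percentage points)

* the flask that comes out highest in amount of target, in percent of the substrate charged, or "all alike" when all lie within 1.5 percentage points (south-east / south / east / west / all alike)
* target at the end, in percent of the substrate charged, south-east
* target at the end, in percent of the substrate charged, south
* target at the end, in percent of the substrate charged, east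
* target at the end, in percent of the substrate charged, west



I stopped the teal reckoning at 20.0 h, and the two later teal readings stand at 4.2% and 3.4%. A loss constant k, the natural logarithm of the inverse fraction left divided by the hours elapsed, then reads 0.00934 h⁻¹ in violet and 0.0427 h⁻¹ in teal, faster than violet. So the two temperatures give an apparent activation energy Ea of 41.5 kJ mol⁻¹, but the runs also differ in partner, and I assumed that partner leaves this figure alone.

With that energy the 40 h of south at −10 °C count as 18.7 h of violet, and this is what I carried: the equivalent time, the hours a reference run needs to reach the stage a flask reaches in its own hours, found by scaling those hours with the Arrhenius factor between the two temperatures. South therefore sits between the first two violet readings, where interpolation gives 7.78%. I assumed that target scales with the equivalents of partner, which gives my own 15.6%. East counts 52.0 h, more than south, so I put south highest.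

The forecast also named south, holding that “cold flasks retain most of their peak”, with south-east 4.8%, south 8.5%, east 7% and west 3%. My south figure stands above its high end of 11%.

The flasks gave south-east 5.09%, south 15.2%, east 10.1% and west 2.67%, so south came out highest.

    substrate + target → side product (k = 33.0 L mol⁻¹ h⁻¹, Ea = 61.0 kJ mol⁻¹)
    substrate + partner ⇌ isomer of the product (K = 44.0 L mol⁻¹, k = 1.30 L mol⁻¹ h⁻¹, Ea = 64.0 kJ mol⁻¹, ΔH = −53.0 kJ mol⁻¹)
    2 substrate → homo dimer (k = 10.0 L mol⁻¹ h⁻¹, Ea = 59.0 kJ mol⁻¹)
    substrate + partner ⇌ target (K = 20.0 L mol⁻¹, k = 2.40 L mol⁻¹ h⁻¹, Ea = 49.0 kJ mol⁻¹, ΔH = 14.0 kJ mol⁻¹)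
    (constants at 20 °C)

South, at 18.7 h of violet, read 15.2%, and west minus south stood at −13 percentage points; in the run with the effect of temperature taken off the conversion of substrate + target into side product, that difference was −5 points, so that effect is one part of the difference. The west flask read at 10 h counts 16.3 h of teal, where the teal readings scaled by partner give 8.67%, and that flask held 7.89%.

The data are simulated for an exercise; the scatter is artificial.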